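Everything rests on breaking the C1–C10 bond of the ten-membered carbocycle (C1–C10). In the epoxide fused to that ring, oxygen bridges the C10 methine and the quaternary C1 bearing the C14 acetoxymethyl arm; an allylic alcohol at C10 whose alkene is the exocyclic C1=C14 methylene therefore holds this epoxide in masked form. A ligand-controlled Nozaki–Hiyama–Kishi addition of the C1 alkenyl iodide to the C10 aldehyde closes the ring, makes C1–C10 and sets C10 in one operation; the carbinol then passes its configuration on to C1. The precursor is an open-chain 2-iodoalkene/(Z)-enone/aldehyde that already carries the C8–C11 spiro-epoxide, set by Sharpless epoxidation.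

Key step: step 14

Remark: atoms are labelled as in the target (C1 epoxide carbon bearing C14H2OAc, then C2, C3, C4=C5 with C15H3 on C5, C6 ketone, C7, spiro C8, C9, C10 epoxide CH, exocyclic epoxide carbon C11 with C12H3 and C13H2OAc); it is assumed that one antipode of the valinol-derived sulfonamide ligand delivers C1 to the Re face of the C10 aldehyde, to be settled by running both once, and that 1 and 15 are bought.

Step 1
Reactants: 1 tert-butyl(but-3-yn-1-yloxy)dimethylsilane
Product: 3 5-(tert-butyldimethylsilyloxy)pent-2-yn-1-ol, via lithium acetylide 2 (not isolated)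
Conditions: n-BuLi, THF, −78 °C; (CH2O)n, −78 °C → rt
Reagents that add atoms: formaldehyde (from paraformaldehyde), C=O
Why: Acetylide hydroxymethylation, in which n-BuLi removes only the alkynyl proton and the acetylide 2 adds to formaldehyde, the silyl ether being inert.

Step 2
Reactants: 3 5-(tert-butyldimethylsilyloxy)pent-2-yn-1-ol; 4 methylmagnesium bromide; 5 allyl bromide
Product: 7 (2E)-3-[2-(tert-butyldimethylsilyloxy)ethyl]-2-methylhexa-2,5-dien-1-ol (CH2OH cis to allyl, methyl cis to the silyloxyethyl arm), via cyclic alkenylmagnesium alkoxide 6 (not isolated)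
Conditions: MeMgBr (4 equiv), CuI (10 mol %), THF, 0 °C → reflux; then allyl bromide, 0 °C → rt
Reagents that add atoms: none
Why: Copper-catalysed anti-carbomagnesiation of a 2-alkyn-1-ol with electrophilic trapping, in which the magnesium alkoxide should direct methyl to C11 and magnesium to C8 inside the five-membered chelate 6, so that allylation with retention fixes the tetrasubstituted alkene geometry needed for C8 and C11.

Step 3
Reactants: 7 (2E)-3-[2-(tert-butyldimethylsilyloxy)ethyl]-2-methylhexa-2,5-dien-1-ol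
Product: 8 [(2S,3S)-3-[2-(tert-butyldimethylsilyloxy)ethyl]-2-methyl-3-(prop-2-en-1-yl)oxiran-2-yl]methanol
Conditions: Ti(OiPr)4 (10 mol %), L-(+)-diethyl tartrate (12 mol %), t-BuOOH, 4 Å MS, CH2Cl2, −20 °C
Reagents that add atoms: tert-butyl hydroperoxide, CC(C)(C)OO
Why: Katsuki–Sharpless asymmetric epoxidation, which should touch only the allylic alcohol alkene; L-(+)-diethyl tartrate selects the face that makes C11 S, and syn oxygen transfer turns the fixed alkene geometry into S at C8, so both quaternary centres are set together.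

Step 4
Reactants: 8 [(2S,3S)-3-[2-(tert-butyldimethylsilyloxy)ethyl]-2-methyl-3-(prop-2-en-1-yl)oxiran-2-yl]methanol
Product: 9 [(2S,3S)-3-[2-(tert-butyldimethylsilyloxy)ethyl]-2-methyl-3-(prop-2-en-1-yl)oxiran-2-yl]methyl acetate
Conditions: Ac2O, pyridine, DMAP (cat.), CH2Cl2, 0 °C → rt
Reagents that add atoms: acetic anhydride, CC(=O)OC(C)=O
Why: DMAP-catalysed acylation of the primary alcohol should install the C13 acetate of the target, which then serves as its own protecting group.

Step 5
Reactants: 9 [(2S,3S)-3-[2-(tert-butyldimethylsilyloxy)ethyl]-2-methyl-3-(prop-2-en-1-yl)oxiran-2-yl]methyl acetate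
Product: 10 [(2S,3S)-3-(2-hydroxyethyl)-2-methyl-3-(prop-2-en-1-yl)oxiran-2-yl]methyl acetate
Conditions: Bu4NF, AcOH (1:1), THF, 0 °C → rt
Reagents that add atoms: none
Why: Fluoride-mediated desilylation of the primary silyl ether, buffered with acetic acid so that neither the acetate nor the epoxide should be attacked.

Step 6
Reactants: 10 [(2S,3S)-3-(2-hydroxyethyl)-2-methyl-3-(prop-2-en-1-yl)oxiran-2-yl]methyl acetate
Product: 11 [(2S,3S)-2-methyl-3-(2-oxoethyl)-3-(prop-2-en-1-yl)oxiran-2-yl]methyl acetate
Conditions: Dess–Martin periodinane, pyridine, CH2Cl2, 0 °C → rt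
Reagents that add atoms: none
Why: Dess–Martin oxidation of the primary alcohol under pyridine buffering should give the aldehyde without beta-elimination of the epoxide, and 11 is used without storage.

Step 7
Reactants: 12 pent-4-yn-1-ol
Product: 13 4-(trimethylstannyl)pent-4-en-1-ol
Conditions: Me3SnSnMe3, MeLi, THF, −20 °C; CuBr·SMe2, −63 °C; then 12, MeOH, −78 → −63 °C
Reagents that add atoms: (trimethylstannyl)copper dimethyl sulfide complex Me3SnCu·SMe2, C[Sn](C)(C)[Cu].CSC
Why: Stannylcupration of a terminal alkyne with protonation by methanol in the flask should trap the internal-tin adduct of the reversible syn addition, giving the 2-stannyl-1-alkene that masks the C1 iodoalkene until step 12.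

Step 8
Reactants: 13 4-(trimethylstannyl)pent-4-en-1-ol
Product: 14 4-(trimethylstannyl)pent-4-enal
Conditions: Dess–Martin periodinane, pyridine, CH2Cl2, 0 °C
Reagents that add atoms: none
Why: Dess–Martin oxidation of the primary alcohol, with pyridine to prevent protodestannylation by the acetic acid released.

Step 9
Reactants: 14 4-(trimethylstannyl)pent-4-enal; 15 ethyltriphenylphosphonium iodide
Product: 19 [(5Z)-6-iodohepta-1,5-dien-2-yl]trimethylstannane, via ethylidenetriphenylphosphorane 16 (not isolated), via (1-iodoethyl)triphenylphosphonium iodide 17 (not isolated), via (1-iodoethylidene)triphenylphosphorane 18 (not isolated)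
Conditions: n-BuLi, THF, rt; I2, −78 °C; NaN(SiMe3)2, −20 °C; then 14, −78 °C → rt
Reagents that add atoms: iodine, II
Why: Stork–Zhao-type Wittig olefination, in which the unstabilised alpha-iodo ylide 18 should react under kinetic control to put iodine cis to the chain (Z), the stannane surviving because the iodine is consumed in forming 17 before the aldehyde is added.

Step 10
Reactants: 11 [(2S,3S)-2-methyl-3-(2-oxoethyl)-3-(prop-2-en-1-yl)oxiran-2-yl]methyl acetate; 19 [(5Z)-6-iodohepta-1,5-dien-2-yl]trimethylstannane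
Product: 21 [(2S,3S)-3-[(3Z)-2-hydroxy-3-methyl-7-(trimethylstannyl)octa-3,7-dien-1-yl]-2-methyl-3-(prop-2-en-1-yl)oxiran-2-yl]methyl acetate (both C6 epimers), via acyclic alkenylchromium dichloride 20 (not isolated)
Conditions: CrCl2 (6 equiv), NiCl2 (2 mol %), DMSO, rt
Reagents that add atoms: none
Why: Intermolecular Nozaki–Hiyama–Kishi coupling, in which zerovalent nickel should insert only into the C–I bond and the alkenylchromium 20 should add to the aldehyde with retention of the (Z) geometry while acetate, epoxide, allyl group and stannane stay intact; the C6 carbinol forms as an epimer mixture that step 11 removes.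

Step 11
Reactants: 21 [(2S,3S)-3-[(3Z)-2-hydroxy-3-methyl-7-(trimethylstannyl)octa-3,7-dien-1-yl]-2-methyl-3-(prop-2-en-1-yl)oxiran-2-yl]methyl acetate
Product: 22 [(2S,3S)-2-methyl-3-[(3Z)-3-methyl-2-oxo-7-(trimethylstannyl)octa-3,7-dien-1-yl]-3-(prop-2-en-1-yl)oxiran-2-yl]methyl acetate
Conditions: Dess–Martin periodinane, pyridine, CH2Cl2, 0 °C
Reagents that add atoms: none
Why: Dess–Martin oxidation of the allylic alcohol should give the (Z)-enone and erase the C6 stereocentre, the pyridine buffer guarding against Z to E isomerisation and epoxide opening.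

Step 12
Reactants: 22 [(2S,3S)-2-methyl-3-[(3Z)-3-methyl-2-oxo-7-(trimethylstannyl)octa-3,7-dien-1-yl]-3-(prop-2-en-1-yl)oxiran-2-yl]methyl acetate
Product: 23 [(2S,3S)-3-[(3Z)-7-iodo-3-methyl-2-oxoocta-3,7-dien-1-yl]-2-methyl-3-(prop-2-en-1-yl)oxiran-2-yl]methyl acetate
Conditions: I2 (1.05 equiv), CH2Cl2, 0 °C, dark; aq Na2S2O3
Reagents that add atoms: iodine, II
Why: Iododestannylation, an ipso substitution of the C–Sn bond that should be far faster than any reaction of iodine with the allyl group or the electron-poor enone, unmasks the 2-iodoalkene only after the other alkenyl iodide has been used.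

Step 13
Reactants: 23 [(2S,3S)-3-[(3Z)-7-iodo-3-methyl-2-oxoocta-3,7-dien-1-yl]-2-methyl-3-(prop-2-en-1-yl)oxiran-2-yl]methyl acetate
Product: 25 [(2S,3S)-3-[(3Z)-7-iodo-3-methyl-2-oxoocta-3,7-dien-1-yl]-2-methyl-3-(2-oxoethyl)oxiran-2-yl]methyl acetate, via vicinal diol 24 (not isolated)
Conditions: OsO4 (2 mol %), NaIO4, 2,6-lutidine, dioxane/H2O 3:1, rt
Reagents that add atoms: osmium tetroxide, O=[Os](=O)(=O)=O; sodium periodate, [Na+].[O-][I](=O)(=O)=O; water, O
Why: Lemieux–Johnson cleavage, in which OsO4 should dihydroxylate the monosubstituted alkene in preference to the iodine-deactivated C1=C14 and the conjugated C4=C5 bonds, and periodate cleaves diol 24 at the near-neutral pH kept by 2,6-lutidine; 25 is used at once.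

Step 14
Reactants: 25 [(2S,3S)-3-[(3Z)-7-iodo-3-methyl-2-oxoocta-3,7-dien-1-yl]-2-methyl-3-(2-oxoethyl)oxiran-2-yl]methyl acetate
Product: 27 [(2S,3S,6Z,11S)-11-hydroxy-2,6-dimethyl-10-methylidene-5-oxo-1-oxaspiro[2.9]dodec-6-en-2-yl]methyl acetate (route labels 8S,10S,11S), via cyclising alkenylchromium dichloride 26 (not isolated)
Conditions: CrCl2 (6 equiv), N-[2-(4-isopropyl-4,5-dihydro-1,3-oxazol-2-yl)-6-methylphenyl]methanesulfonamide (one antipode, 6.6 equiv), Et3N (6.6 equiv), THF, rt, premixed; then NiCl2 (20 mol %) and 25 added over 12 h, 2 mM, rt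
Reagents that add atoms: none
Why: Zerovalent nickel, made from NiCl2 by CrCl2, inserts into the C1–I bond and hands the alkenyl group to chromium that carries the deprotonated chiral sulfonamide, and the trivalent alkenylchromium 26 adds to the C10 aldehyde, iodide leaving as CrCl2I. The closest known reaction type is the intramolecular Nozaki–Hiyama–Kishi closure of medium and large rings run with a stoichiometric chromium–sulfonamide reagent. The ten-membered carbocycle (C1–C10) closes in the 10-exo-trig mode, C1 attacking the C10 carbonyl carbon while the carbonyl oxygen stays outside the new ring. The only new stereocentre, C10, is controlled by the ligand on chromium, whose antipode is chosen so that C1 reaches the Re face and the (10S) carbinol results; the C8 centre, beta to the aldehyde, can only add to or subtract from this reagent control. The step needs addition to the aldehyde and not to the C6 ketone, which the lower electrophilicity of the conjugated ketone secures, and ring closure in place of oligomerisation, which slow addition at 2 mM and the bend imposed by the (Z)-C4=C5 bond and the C8 spiro centre favour. The neutral, non-enolising medium should leave the spiro-epoxide (beta to both carbonyls), the (Z)-enone and the acetate untouched.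

Step 15
Reactants: 27 [(2S,3S,6Z,11S)-11-hydroxy-2,6-dimethyl-10-methylidene-5-oxo-1-oxaspiro[2.9]dodec-6-en-2-yl]methyl acetate
Product: 28 [(2S,3S,6Z,10R,11S)-10,11-dihydroxy-10-(hydroxymethyl)-2,6-dimethyl-5-oxo-1-oxaspiro[2.9]dodec-6-en-2-yl]methyl acetate (route labels 1R,8S,10S,11S)
Conditions: OsO4 (5 mol %), N-methylmorpholine N-oxide (1.1 equiv), acetone/H2O, 0 °C
Reagents that add atoms: osmium tetroxide, O=[Os](=O)(=O)=O; N-methylmorpholine N-oxide, C[N+]1([O-])CCOCC1; water, O
Why: Upjohn dihydroxylation should take the electron-rich exocyclic C1=C14 bond and not the enone, and C1 is set by relay from C10, because in the rotamer that avoids A(1,2) strain (C10–H eclipsing C1–C2) the C10–C9 ring bond covers one face and osmium adds to the other, the one carrying the C10 hydroxyl, so that C1 is R.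

Step 16
Reactants: 28 [(2S,3S,6Z,10R,11S)-10,11-dihydroxy-10-(hydroxymethyl)-2,6-dimethyl-5-oxo-1-oxaspiro[2.9]dodec-6-en-2-yl]methyl acetate
Product: 29 {(2S,3S,6Z,10R,11S)-10-[(acetyloxy)methyl]-10,11-dihydroxy-2,6-dimethyl-5-oxo-1-oxaspiro[2.9]dodec-6-en-2-yl}methyl acetate
Conditions: AcCl (1.1 equiv), 2,4,6-collidine, CH2Cl2, −78 °C
Reagents that add atoms: acetyl chloride, CC(=O)Cl
Why: Kinetically selective acylation, in which acetyl chloride with collidine at low temperature should acetylate the unhindered primary C14 hydroxyl and leave the secondary C10 and tertiary C1 hydroxyls free.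

Step 17
Reactants: 29 {(2S,3S,6Z,10R,11S)-10-[(acetyloxy)methyl]-10,11-dihydroxy-2,6-dimethyl-5-oxo-1-oxaspiro[2.9]dodec-6-en-2-yl}methyl acetate
Product: 31 CNP0185847.4, the bis-epoxide diacetate (route labels 1R,8S,10R,11S), via C10 oxyphosphonium ion 30 (not isolated)
Conditions: PPh3, DIAD, THF, 0 °C → rt
Reagents that add atoms: none
Why: Mitsunobu cyclodehydration of a 1,2-diol, in which the less hindered secondary C10 hydroxyl should be activated as 30 and displaced by the tertiary C1 oxygen in a 3-exo-tet closure with inversion at C10, giving the C1–C10 epoxide without base so that the epoxide beta to the C6 ketone and both acetates are kept.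

Compound list
1 | tert-butyl(but-3-yn-1-yloxy)dimethylsilane | C#CCCO[Si](C)(C)C(C)(C)C | starting material
2 | [4-(tert-butyldimethylsilyloxy)but-1-yn-1-yl]lithium | [Li]C#CCCO[Si](C)(C)C(C)(C)C | intermediate
3 | 5-(tert-butyldimethylsilyloxy)pent-2-yn-1-ol | OCC#CCCO[Si](C)(C)C(C)(C)C | intermediate
4 | methylmagnesium bromide | C[Mg]Br | starting material
5 | allyl bromide | C=CCBr | starting material
6 | 3-[2-(tert-butyldimethylsilyloxy)ethyl]-4-methyl-2,5-dihydro-1,2-oxamagnesole (cyclic alkenylmagnesium alkoxide) | CC1=C(CCO[Si](C)(C)C(C)(C)C)[Mg]OC1 | intermediate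
7 | (2E)-3-[2-(tert-butyldimethylsilyloxy)ethyl]-2-methylhexa-2,5-dien-1-ol | OC/C(C)=C(\CC=C)CCO[Si](C)(C)C(C)(C)C | intermediate
8 | [(2S,3S)-3-[2-(tert-butyldimethylsilyloxy)ethyl]-2-methyl-3-(prop-2-en-1-yl)oxiran-2-yl]methanol | CC(C)(C)[Si](C)(C)OCC[C@]1(CC=C)O[C@@]1(C)CO | intermediate
9 | [(2S,3S)-3-[2-(tert-butyldimethylsilyloxy)ethyl]-2-methyl-3-(prop-2-en-1-yl)oxiran-2-yl]methyl acetate | CC(C)(C)[Si](C)(C)OCC[C@]1(CC=C)O[C@@]1(C)COC(C)=O | intermediate
10 | [(2S,3S)-3-(2-hydroxyethyl)-2-methyl-3-(prop-2-en-1-yl)oxiran-2-yl]methyl acetate | OCC[C@]1(CC=C)O[C@@]1(C)COC(C)=O | intermediate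
11 | [(2S,3S)-2-methyl-3-(2-oxoethyl)-3-(prop-2-en-1-yl)oxiran-2-yl]methyl acetate | O=CC[C@]1(CC=C)O[C@@]1(C)COC(C)=O | intermediate
12 | pent-4-yn-1-ol | C#CCCCO | starting material
13 | 4-(trimethylstannyl)pent-4-en-1-ol | C=C(CCCO)[Sn](C)(C)C | intermediate
14 | 4-(trimethylstannyl)pent-4-enal | C=C(CCC=O)[Sn](C)(C)C | intermediate
15 | ethyltriphenylphosphonium iodide | CC[P+](c1ccccc1)(c1ccccc1)c1ccccc1.[I-] | starting material
16 | ethylidenetriphenylphosphorane | CC=P(c1ccccc1)(c1ccccc1)c1ccccc1 | intermediate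
17 | (1-iodoethyl)triphenylphosphonium iodide | CC(I)[P+](c1ccccc1)(c1ccccc1)c1ccccc1.[I-] | intermediate
18 | (1-iodoethylidene)triphenylphosphorane | CC(I)=P(c1ccccc1)(c1ccccc1)c1ccccc1 | intermediate
19 | [(5Z)-6-iodohepta-1,5-dien-2-yl]trimethylstannane | C/C(I)=C/CCC(=C)[Sn](C)(C)C | intermediate
20 | [(2Z)-6-(trimethylstannyl)hepta-2,6-dien-2-yl]chromium dichloride (trivalent chromium) | C/C(=C/CCC(=C)[Sn](C)(C)C)[Cr](Cl)Cl | intermediate
21 | [(2S,3S)-3-[(3Z)-2-hydroxy-3-methyl-7-(trimethylstannyl)octa-3,7-dien-1-yl]-2-methyl-3-(prop-2-en-1-yl)oxiran-2-yl]methyl acetate, both C6 epimers | C=C(CC/C=C(/C)C(O)C[C@]1(CC=C)O[C@@]1(C)COC(C)=O)[Sn](C)(C)C | intermediate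
22 | [(2S,3S)-2-methyl-3-[(3Z)-3-methyl-2-oxo-7-(trimethylstannyl)octa-3,7-dien-1-yl]-3-(prop-2-en-1-yl)oxiran-2-yl]methyl acetate | C=C(CC/C=C(/C)C(=O)C[C@]1(CC=C)O[C@@]1(C)COC(C)=O)[Sn](C)(C)C | intermediate
23 | [(2S,3S)-3-[(3Z)-7-iodo-3-methyl-2-oxoocta-3,7-dien-1-yl]-2-methyl-3-(prop-2-en-1-yl)oxiran-2-yl]methyl acetate | C=C(I)CC/C=C(/C)C(=O)C[C@]1(CC=C)O[C@@]1(C)COC(C)=O | intermediate
24 | [(2S,3S)-3-(2,3-dihydroxypropyl)-3-[(3Z)-7-iodo-3-methyl-2-oxoocta-3,7-dien-1-yl]-2-methyloxiran-2-yl]methyl acetate, both carbinol epimers | C=C(I)CC/C=C(/C)C(=O)C[C@]1(CC(O)CO)O[C@@]1(C)COC(C)=O | intermediate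
25 | [(2S,3S)-3-[(3Z)-7-iodo-3-methyl-2-oxoocta-3,7-dien-1-yl]-2-methyl-3-(2-oxoethyl)oxiran-2-yl]methyl acetate (key-step precursor) | C=C(I)CC/C=C(/C)C(=O)C[C@]3(CC=O)O[C@@]3(C)COC(C)=O | intermediate
26 | alkenylchromium dichloride at C1 of 25 (trivalent chromium, sulfonamide ligand not drawn) | C=C([Cr](Cl)Cl)CC/C=C(/C)C(=O)C[C@]3(CC=O)O[C@@]3(C)COC(C)=O | intermediate
27 | [(2S,3S,6Z,11S)-11-hydroxy-2,6-dimethyl-10-methylidene-5-oxo-1-oxaspiro[2.9]dodec-6-en-2-yl]methyl acetate (key-step product; route labels 8S,10S,11S) | C=C1CC/C=C(/C)C(=O)C[C@]3(C[C@@H]1O)O[C@@]3(C)COC(C)=O | intermediate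
28 | [(2S,3S,6Z,10R,11S)-10,11-dihydroxy-10-(hydroxymethyl)-2,6-dimethyl-5-oxo-1-oxaspiro[2.9]dodec-6-en-2-yl]methyl acetate | OC[C@]1(O)CC/C=C(/C)C(=O)C[C@]3(C[C@@H]1O)O[C@@]3(C)COC(C)=O | intermediate
29 | {(2S,3S,6Z,10R,11S)-10-[(acetyloxy)methyl]-10,11-dihydroxy-2,6-dimethyl-5-oxo-1-oxaspiro[2.9]dodec-6-en-2-yl}methyl acetate | CC(=O)OC[C@]1(O)CC/C=C(/C)C(=O)C[C@]3(C[C@@H]1O)O[C@@]3(C)COC(C)=O | intermediate
30 | C10 (triphenylphosphonio)oxy cation of 29 | CC(=O)OC[C@]1(O)CC/C=C(/C)C(=O)C[C@]3(C[C@@H]1O[P+](c4ccccc4)(c4ccccc4)c4ccccc4)O[C@@]3(C)COC(C)=O | intermediate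
31 | CNP0185847.4: ten-membered (4Z)-enone with a fused C1–C10 epoxide and a C8–C11 spiro-epoxide, acetoxymethyl groups on C1 and C11, methyl groups on C5 and C11 (1R,8S,10R,11S) | CC(=O)OC[C@]12CC/C=C(/C)C(=O)C[C@]3(C[C@H]1O2)O[C@@]3(C)COC(C)=O | target

Total step count: 17. Longest linear sequence: 14 steps (steps 1–6, then 10–17, from 1).

Steps most likely to fail

Step 14. The chain may fold so that its own preference overrides the ligand, delivering C1 to the Si face of the C10 aldehyde (poor facial selectivity), or intermolecular coupling may compete with ring closure. The fallback sets out from 25 and drops reagent control: the ring is closed with CrCl2 and catalytic NiCl2 in DMSO/THF at high dilution without ligand, and any 27 formed is carried on directly. The epimeric [(2S,3S,6Z,11R)-11-hydroxy-2,6-dimethyl-10-methylidene-5-oxo-1-oxaspiro[2.9]dodec-6-en-2-yl]methyl acetate F1 is inverted at C10 by a Mitsunobu reaction with chloroacetic acid (PPh3, DIAD, toluene, 0 °C) to the (10S)-chloroacetate F2. Thiourea with NaHCO3 in ethanol should then remove the chloroacetyl group without touching the acetate, which returns the material to the route at 27.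

Step 15. Osmium may approach the face of C1=C14 remote from the C10 hydroxyl if the ring holds the C10–C9 bond near the alkene plane, it may also oxidise C4=C5, and the new hydroxyls may attack the spiro-epoxide across the ring. The fallback sets out from 27 and replaces steric control by hydroxyl delivery. VO(acac)2 with t-BuOOH in CH2Cl2 should epoxidise only the allylic alcohol alkene from the face of the C10 hydroxyl, giving the C1–C14 spiro-epoxy alcohol F3. Mesylation (MsCl, pyridine, CH2Cl2, 0 °C) gives the epoxy mesylate F4. CsOAc with 18-crown-6 in toluene then opens the C1–C14 epoxide at the primary C14, and the tertiary alkoxide set free closes onto C10 with inversion, so the sequence comes back to the route directly at 31.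

Step 17. The hindered tertiary/secondary diol may stall as the cyclic phosphorane, or ionisation, elimination or acetyl migration may outrun closure. The fallback sets out from 29 and separates activation from closure: selective mesylation of the secondary hydroxyl (MsCl, pyridine, CH2Cl2, −20 → 0 °C) gives the C10 mesylate F5, and Cs2CO3 in dry acetonitrile at 0 °C, which does not attack the acetates, should close the epoxide with inversion at C10, returning at 31.

Further compounds
F1 | step 14 | [(2S,3S,6Z,11R)-11-hydroxy-2,6-dimethyl-10-methylidene-5-oxo-1-oxaspiro[2.9]dodec-6-en-2-yl]methyl acetate | C=C1CC/C=C(/C)C(=O)C[C@]3(C[C@H]1O)O[C@@]3(C)COC(C)=O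
F2 | step 14 | (2S,3S,6Z,11S)-2-[(acetyloxy)methyl]-2,6-dimethyl-10-methylidene-5-oxo-1-oxaspiro[2.9]dodec-6-en-11-yl chloroacetate | C=C1CC/C=C(/C)C(=O)C[C@]3(C[C@@H]1OC(=O)CCl)O[C@@]3(C)COC(C)=O
F3 | step 15 | C1–C14 spiro-epoxide of 27 (1R,8S,10S,11S) | C1O[C@]12CC/C=C(/C)C(=O)C[C@]3(C[C@@H]2O)O[C@@]3(C)COC(C)=O
F4 | step 15 | C10 methanesulfonate of F3 | C1O[C@]12CC/C=C(/C)C(=O)C[C@]3(C[C@@H]2OS(C)(=O)=O)O[C@@]3(C)COC(C)=O
F5 | step 17 | C10 methanesulfonate of 29 | CC(=O)OC[C@]1(O)CC/C=C(/C)C(=O)C[C@]3(C[C@@H]1OS(C)(=O)=O)O[C@@]3(C)COC(C)=O
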